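**The leftover.** In the north-east run at 12.0 min, 68.3 % of the J charged stands as neither J, L nor G, so an unseen pool lies between J and L. The asked share, the selectivity L/(L+G), leaves that pool out of its count.

in all of them: J 39 mM; Q 46.8 mM; Z 78 µM

| run | D | temperature | remark | time |
|---|---|---|---|---|
| north-east | 20 µM | 30 °C | run made earlier |  |
| west | 45 µM | 50 °C | run made earlier |  |
| blue | 30 µM | 65 °C |  | 40 min |
| amber | 30 µM | 35 °C |  | 40 min |
| green | 30 µM |  | at 35 °C until 30 min, from then on at 65 °C | 40 min |
| teal | 30 µM | 50 °C |  | 40 min |

| run | time / min | L / % | G / % | J / % |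
|---|---|---|---|---|
| north-east | 12.0 | 5.6 | 0 | 26.1 |
| north-east | 15.0 | 8.6 | 0.6 | 22.2 |
| north-east | 30.0 | 17.5 | 0.4 | 16.9 |
| north-east | 50.0 | 26.1 | 0.4 | 14.9 |
| north-east | 80.0 | 36.6 | 2.2 | 11.8 |
| north-east | 150 | 49.2 | 6.6 | 8.6 |
| west | 4.00 | 5.5 | 0 | 25.2 |
| west | 6.00 | 8.8 | 0 | 24.5 |
| west | 10.0 | 13.2 | 0.4 | 22.6 |
| west | 15.0 | 20.5 | 1.4 | 20.7 |
| west | 30.0 | 30.5 | 5.1 | 17.0 |
| west | 50.0 | 38.7 | 9.1 | 15.4 |

(scatter of a reading: 0.5 percentage points)

- the flask that comes out highest in share of L in all that became L or G, or "all alike" when all lie within 1.5 percentage points (blue / amber / green / teal / all alike)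
- share of L in all that became L or G, blue
- share of L in all that became L or G, amber
- share of L in all that became L or G, green
- share of L in all that became L or G, teal



**Main step.** With a step to L and nothing else, the share is 100 %. The west run starts close to that, with 8.8 % L against 0 % G at 6.00 min.

**One leak.** G appears late, so it is taken as fed from L, a series reaction with a leak constant k. If L rises roughly straight from zero over a time t, then G/L = kt/2, and the share is 1/(1 + kt/2). The slope of L cancels in this ratio, so D, which differs between the runs, is assumed to have no part in it. L does curve, which inflates the k read here, but the same curvature returns when k is used. The last readings give 0.00179 min⁻¹ at 30 °C and 0.00941 min⁻¹ at 50 °C. The scatter is 7.58 % of the north-east G, so these are soft values.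

**Adding temperature.** The two readings give an activation energy of 67.6 kJ mol⁻¹. That puts k at 0.00276 min⁻¹ for 35 °C, and the leak constant at 65 °C at 0.0287 min⁻¹, the fraction of standing L turned to G each minute. At 40 min the reckoned shares are 94.8 % for amber, 84.2 % for teal and 63.5 % for blue. The early slope of L in the west run is 2.56 times that in the north-east run, but D and temperature differ together between them, so that factor cannot be put down to temperature, and the bend of L at green's change is not reckoned. As a rough figure, green is given one straight L, with the cold k before 30 min and the hot k after. That gives 78.0 % for green. Amber comes out highest.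

**The forecast.** It names amber, with 95 % for amber, 87 % for teal, 81 % for green and 70 % for blue, holding that “G shows a lag, so it comes from L in a sequential step”; its teal, green and blue stand higher than the figures here.

**Flasks read.** Amber stands highest at 94.4 %, then teal at 84.4 %, green at 82.3 % and blue at 66.6 %.

    J + D ⇌ D + X (K = 3.70, k = 180 M⁻¹ s⁻¹, Ea = 44.0 kJ mol⁻¹, ΔH = −15.0 kJ mol⁻¹)
    Q + Z + X → Z + L (k = 59.0 M⁻² s⁻¹, Ea = 35.0 kJ mol⁻¹)
    Q + L → G (k = 0.00120 M⁻¹ s⁻¹, Ea = 63.0 kJ mol⁻¹)
    (constants at 35 °C)

**Blue's ledger.** For blue left until 1.0 h, the kept k reckons 53.7 %, and that neighbour flask stands at 59.4 %. At 40.0 min, blue makes L 1.31 times as fast as it uses L up. Blue's Q then goes to L 1.3 times as fast as to G, with 41 % of its Q left.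

The data are simulated from invented constants.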